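- Slowness came first in Saturday's flask: after 40.0 min it held 13.0 % target, so I could not read its end and borrowed one from Wednesday's run.

| setting | Saturday's | Wednesday's | flask |
|---|---|---|---|
| starting material | 0.25 M | 0.12 M | 0.25 M |
| second substrate | 2 equiv | 2 equiv | 2.00 equiv |
| solid reagent | 1.2 equiv | 1.2 equiv | 1.20 equiv |
| free catalyst | 2.5 mol% | 2.5 mol% | 2.5 mol% |
| remark | the very flask that is asked about, followed so far | run made earlier |  |
| time |  |  | 3.0 h |

| run | time / min | target / % |
|---|---|---|
| Saturday's | 3.00 | 1.3 |
| Saturday's | 5.00 | 0.3 |
| Saturday's | 8.00 | 0.8 |
| Saturday's | 12.0 | 1.7 |
| Saturday's | 20.0 | 3.6 |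
| Saturday's | 40.0 | 13.0 |
| Wednesday's | 10.0 | 0.9 |
| Wednesday's | 15.0 | 2.7 |
| Wednesday's | 30.0 | 13.5 |
| Wednesday's | 50.0 | 28.0 |
| Wednesday's | 80.0 | 36.9 |
| Wednesday's | 120 | 38.2 |

(readings scatter by 0.5 percentage points)

- solid reagent is a solid; its amount is given per volume of the solution
- at the start none of the solid reagent is in solution

- summer: doubling the amount of free catalyst, all else as stated
- spring: doubling the dissolution coefficient of the solid reagent, all else as stated
- noon: doubling the solubility of the solid reagent, all else as stated

- target at 3.0 h, in percent of the starting material charged
- the change that raises the amount of target at 3.0 h, in percent of the starting material charged most ("none" if none brings more than 2 percentage points) (summer / spring / noon / none)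
- amount of target at 3.0 h, in percent of the starting material charged, after noon

- The bench rule names the reagent in deficit as the limiting reagent. With 1.20 equiv of solid reagent, that is the starting material, and the yield should climb towards complete conversion.
- Wednesday's run broke the rule: from 80.0 min to 120 min target rose by 1.3 percentage points, to 38.2 %, against a scatter of 0.5 points.
- I supposed that the 1.2 equiv of solid reagent had been used up there and that a path through the second substrate had shared it. Wednesday's last reading over the charge gave 0.318; I called this the target share, the fraction of the solid reagent charged that ends as target.
- The border of the rule is where target share times solid charge reaches one. These charges gave 0.382, so I took the solid reagent as the limiting reagent.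
- Saturday's flask needed 40.0 min for about the target that Wednesday's run had at 30.0 min, a stretch of 1.33 as read. I therefore estimated that Saturday's flask would go flat by about 160 min, earlier than 3.0 h, and I committed to 38.2 %.
- The forecast gave 35 %, lower than my figure, with 39 % after noon and summer as the best change: “Doubling the catalyst should raise the ceiling most”.

    starting material + free catalyst ⇌ catalyst intermediate A (K = 21.0 M⁻¹, k = 437 M⁻¹ min⁻¹)
    partner + catalyst intermediate A → free catalyst + target (k = 19.3 M⁻¹ min⁻¹)
    second substrate + free catalyst ⇌ catalyst intermediate B (K = 632 M⁻¹, k = 17.1 M⁻¹ min⁻¹)
    partner + catalyst intermediate B → free catalyst + second product (k = 13.3 M⁻¹ min⁻¹)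
    solid reagent ⇌ partner, rate k5*(cs5 - [partner]) while solid is left; crystals form when [partner] > cs5 (solubility = 0.190 M, k = 0.0223 min⁻¹)

- The flask gave 35.8 %, a target share of 0.298, with 0.0052 % of the solid reagent left. The best change was noon, giving 45.1 %, while summer moved the target by −8.2 points.
- The neighbour whose second substrate stood at 5.00 equiv gave 17.5 %, a target share of 0.146.
- At 3.00 h in the flask, partner, the dissolved solid reagent, had a half-life of 0.14 h by the step through catalyst intermediate B, the resting state at 97.6 % of the catalyst charged.
- By the step through catalyst intermediate A its half-life was longer, at 5.2 h, which is 36.4 times the first.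

The earlier runs and the new flask were computed with constants of no real substance; the scatter is artificial.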